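**Retrosynthetic overview** (cembrane numbering: ring C1–C14, lactone carbons C15–C17)
- The C3–C4 epoxide and the C13 acetate are installed last, on a macrocyclic 3E,6E-diene diol.
- The 14-membered ring is closed at C4–C5 by a palladium-catalyzed decarboxylative allyl–alkenyl coupling between a vinyl cyclic carbonate (C5–C8) and an alkenyl pinacol boronate (C4); this also creates the E C6=C7 alkene and frees the C8 tertiary alcohol.
- The cis-fused α-methylene-γ-butyrolactone (C1, C14) comes from an indium-mediated, chelation-controlled allylation/lactonization that joins an α-hydroxy aldehyde (C5–C14) to a (Z)-2-(bromomethyl)-2-alkenoate (C1–C4, C15–C17).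
- The aldehyde fragment comes from a Brown crotylation product (C10–C14; sets C12, C13) and a Sharpless-resolved epoxy alcohol (C5–C9; sets C8), joined at C9–C10 by a Grignard epoxide opening.
- The bromide fragment comes from pent-3-yn-1-ol and methyl propiolate. Ring order: lactone, then macrocycle, then epoxide.

Assumption: chiral reagents and ligands ((+)-Ipc2BOMe, D-(−)-diisopropyl tartrate, the Shi ketone), protecting-group reagents and small atom-transfer reagents count as reagents, not starting materials; 2,2-dimethoxyacetaldehyde is used as its commercial anhydrous solution.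

**Route**

Step 1
Reactants: 1 cis-but-2-ene; 2 2,2-dimethoxyacetaldehyde
Product: 6 (2R,3S)-1,1-dimethoxy-3-methylpent-4-en-2-ol, via (Z)-but-2-enylpotassium 3 (not isolated), via (Z)-crotyldiisopinocampheylborane 4 (not isolated), via borinate ester 5 (not isolated)
Conditions: KOt-Bu, n-BuLi, THF, −78 to −45 °C; (+)-Ipc2BOMe, −78 °C; BF3·OEt2; 2, −78 °C; then NaOH, H2O2, rt
Reagents that add atoms: none
Why: Brown asymmetric crotylboration through a closed chair transition state, in which the Z crotyl geometry gives the 12,13-syn relationship and the isopinocampheyl groups derived from (−)-α-pinene direct attack to the Re face of the aldehyde, setting C13 as R and C12 as S.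

Step 2
Reactants: 6 (2R,3S)-1,1-dimethoxy-3-methylpent-4-en-2-ol
Product: 7 triethyl{[(2R,3S)-1,1-dimethoxy-3-methylpent-4-en-2-yl]oxy}silane
Conditions: Et3SiCl, imidazole, DMAP (cat.), CH2Cl2, 0 °C to rt
Reagents that add atoms: chlorotriethylsilane CC[Si](Cl)(CC)CC
Why: Silylation masks the C13 hydroxyl so that a Grignard reagent can later be made at the chain end; no stereocenter is touched.

Step 3
Reactants: 7 triethyl{[(2R,3S)-1,1-dimethoxy-3-methylpent-4-en-2-yl]oxy}silane
Product: 9 (3S,4R)-5,5-dimethoxy-3-methyl-4-(triethylsilyloxy)pentan-1-ol, via B-alkyl-9-BBN adduct 8 (not isolated)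
Conditions: 9-BBN, THF, 0 °C to rt; then NaOH, H2O2, 0 °C
Reagents that add atoms: hydrogen peroxide OO
Why: Anti-Markovnikov hydroboration–oxidation with bulky 9-BBN functionalizes only the terminal carbon (C10) and leaves both stereocenters untouched.

Step 4
Reactants: 9 (3S,4R)-5,5-dimethoxy-3-methyl-4-(triethylsilyloxy)pentan-1-ol
Product: 10 {[(2R,3S)-5-bromo-1,1-dimethoxy-3-methylpentan-2-yl]oxy}triethylsilane
Conditions: CBr4, PPh3, CH2Cl2, 0 °C
Reagents that add atoms: carbon tetrabromide BrC(Br)(Br)Br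
Why: Appel bromination converts the primary alcohol to the bromide under neutral conditions that keep the acetal and silyl ether intact.

Step 5
Reactants: 11 2-methylprop-2-enal (methacrolein)
Product: 12 racemic 2-methylpenta-1,4-dien-3-ol
Conditions: CH2=CHMgBr, THF, −78 to 0 °C; aq. NH4Cl
Reagents that add atoms: vinylmagnesium bromide C=C[Mg]Br
Why: 1,2-Addition of a vinyl Grignard reagent to the enal gives the racemic bis-allylic alcohol needed for the kinetic resolution.

Step 6
Reactants: 12 racemic 2-methylpenta-1,4-dien-3-ol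
Product: 13 (1R)-1-[(2S)-2-methyloxiran-2-yl]prop-2-en-1-ol
Conditions: Ti(OiPr)4 (10 mol%), D-(−)-diisopropyl tartrate (12 mol%), t-BuOOH (0.45 equiv), 4 Å molecular sieves, CH2Cl2, −20 °C
Reagents that add atoms: tert-butyl hydroperoxide CC(C)(C)OO
Why: Sharpless asymmetric epoxidation in kinetic-resolution mode, in which the (R)-alcohol reacts fast at its more electron-rich 1,1-disubstituted alkene to give the erythro epoxy alcohol (C8 set as S; C7 is R but is erased in step 16), while the (S)-alcohol stays behind (maximum yield about 45%).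

Step 7
Reactants: 10 {[(2R,3S)-5-bromo-1,1-dimethoxy-3-methylpentan-2-yl]oxy}triethylsilane; 13 (1R)-1-[(2S)-2-methyloxiran-2-yl]prop-2-en-1-ol
Product: 16 (3R,4S,8S,9R)-10,10-dimethoxy-4,8-dimethyl-9-(triethylsilyloxy)dec-1-ene-3,4-diol, via Grignard reagent 14 (not isolated), via chloromagnesium alkoxide 15 (not isolated)
Conditions: 10, Mg, THF, rt; 13, i-PrMgCl (1.0 equiv), THF, −40 °C; CuI (10 mol%), −40 to −10 °C; aq. NH4Cl
Reagents that add atoms: none
Why: Copper-catalyzed Grignard opening of the 2,2-disubstituted epoxide at its CH2 terminus (SN2) forms the C9–C10 bond without touching C8, the hydroxyl of 13 being first converted to its magnesium alkoxide so that no Grignard reagent is wasted.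

Step 8
Reactants: 16 (3R,4S,8S,9R)-10,10-dimethoxy-4,8-dimethyl-9-(triethylsilyloxy)dec-1-ene-3,4-diol
Product: 17 (4S,5R)-4-[(4S,5R)-6,6-dimethoxy-4-methyl-5-(triethylsilyloxy)hexyl]-4-methyl-5-vinyl-1,3-dioxolan-2-one
Conditions: 1,1′-carbonyldiimidazole, DMAP (cat.), toluene, 60 °C
Reagents that add atoms: 1,1′-carbonyldiimidazole O=C(n1ccnc1)n1ccnc1
Why: Carbonylation of the 1,2-diol gives the five-membered vinyl cyclic carbonate, an acid-stable precursor of the π-allyl electrophile, with retention at C8.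

Step 9
Reactants: 17 (4S,5R)-4-[(4S,5R)-6,6-dimethoxy-4-methyl-5-(triethylsilyloxy)hexyl]-4-methyl-5-vinyl-1,3-dioxolan-2-one
Product: 18 (2R,3S)-2-hydroxy-3-methyl-6-[(4S,5R)-4-methyl-2-oxo-5-vinyl-1,3-dioxolan-4-yl]hexanal
Conditions: CF3CO2H/H2O/CHCl3 (4:1:8), 0 °C to rt; used crude
Reagents that add atoms: water O
Why: Aqueous acid hydrolysis removes the triethylsilyl ether and unmasks the dimethyl acetal in one operation, the cyclic carbonate being acid-stable, and the α-hydroxy aldehyde is used at once to avoid dimerization or epimerization at C13.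

Step 10
Reactants: 19 pent-3-yn-1-ol
Product: 21 (E)-4-iodopent-3-en-1-ol, via alkenylzirconocene 20 (not isolated)
Conditions: Cp2Zr(H)Cl (2.5 equiv), THF, rt to 45 °C; then I2, 0 °C
Reagents that add atoms: iodine II
Why: Hydrozirconation–iodination: syn addition of Zr–H, with equilibration by excess Cp2Zr(H)Cl placing zirconium on the methyl-bearing carbon, then iodinolysis with retention gives the E alkenyl iodide (iodine trans to the CH2 chain).

Step 11
Reactants: 21 (E)-4-iodopent-3-en-1-ol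
Product: 22 (Z)-4-(4,4,5,5-tetramethyl-1,3,2-dioxaborolan-2-yl)pent-3-en-1-ol
Conditions: B2pin2, PdCl2(PPh3)2 (3 mol%), PPh3 (6 mol%), KOPh, toluene, 50 °C
Reagents that add atoms: bis(pinacolato)diboron CC1(C)OB(OC1(C)C)B1OC(C)(C)C(C)(C)O1
Why: Miyaura borylation of the alkenyl iodide proceeds with retention of olefin geometry, so boron stays trans to the CH2 chain.

Step 12
Reactants: 22 (Z)-4-(4,4,5,5-tetramethyl-1,3,2-dioxaborolan-2-yl)pent-3-en-1-ol
Product: 23 (Z)-4-(4,4,5,5-tetramethyl-1,3,2-dioxaborolan-2-yl)pent-3-enal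
Conditions: Dess–Martin periodinane, NaHCO3, CH2Cl2, 0 °C; used at once
Reagents that add atoms: none
Why: Buffered Dess–Martin oxidation gives the β,γ-unsaturated aldehyde without base-promoted conjugation.

Step 13
Reactants: 23 (Z)-4-(4,4,5,5-tetramethyl-1,3,2-dioxaborolan-2-yl)pent-3-enal; 24 methyl propiolate
Product: 26 methyl (5Z)-3-hydroxy-2-methylidene-6-(4,4,5,5-tetramethyl-1,3,2-dioxaborolan-2-yl)hept-5-enoate (racemic at C3), via vinylalane 25 (not isolated)
Conditions: 24, i-Bu2AlH, N-methylmorpholine N-oxide, THF, 0 °C; then 23, 0 °C to rt; aq. potassium sodium tartrate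
Reagents that add atoms: none
Why: Vinylalumination (hydroalumination of the propiolate to the α-aluminoacrylate, then 1,2-addition) gives the Morita–Baylis–Hillman-type adduct under non-basic conditions that do not isomerize the aldehyde, and the racemic carbinol center is erased in step 14.

Step 14
Reactants: 26 methyl (5Z)-3-hydroxy-2-methylidene-6-(4,4,5,5-tetramethyl-1,3,2-dioxaborolan-2-yl)hept-5-enoate
Product: 27 methyl (2Z,5Z)-2-(bromomethyl)-6-(4,4,5,5-tetramethyl-1,3,2-dioxaborolan-2-yl)hepta-2,5-dienoate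
Conditions: N-bromosuccinimide, Me2S, CH2Cl2, 0 °C to rt
Reagents that add atoms: N-bromosuccinimide O=C1CCC(=O)N1Br
Why: SN2′ bromination of the Morita–Baylis–Hillman alcohol (Corey–Kim-type activation) gives the thermodynamically preferred Z allylic bromide, with the C2 chain cis to CH2Br.

Step 15
Reactants: 18 (2R,3S)-2-hydroxy-3-methyl-6-[(4S,5R)-4-methyl-2-oxo-5-vinyl-1,3-dioxolan-4-yl]hexanal; 27 methyl (2Z,5Z)-2-(bromomethyl)-6-(4,4,5,5-tetramethyl-1,3,2-dioxaborolan-2-yl)hepta-2,5-dienoate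
Product: 30 (4S,5R)-5-{(1R,2S)-1-hydroxy-2-methyl-5-[(4S,5R)-4-methyl-2-oxo-5-vinyl-1,3-dioxolan-4-yl]pentyl}-3-methylidene-4-[(2Z)-3-(4,4,5,5-tetramethyl-1,3,2-dioxaborolan-2-yl)but-2-en-1-yl]oxolan-2-one, via allylindium reagent 28 (not isolated), via hydroxy ester 29 (not isolated)
Conditions: In powder, THF/H2O (1:1), rt; then TsOH·H2O (cat.), CH2Cl2, rt
Reagents that add atoms: none
Why: Indium-mediated Barbier allylation then lactonization, in which the free α-hydroxyl and the carbonyl oxygen chelate indium so that addition gives the 13,14-syn diol (C14 R), and the Z allylindium reacts at its γ-carbon through a chair transition state to give the 1,14-syn adduct (C1 S) that closes to the cis-fused α-methylene-γ-butyrolactone.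

Step 16
Reactants: 30 (4S,5R)-5-{(1R,2S)-1-hydroxy-2-methyl-5-[(4S,5R)-4-methyl-2-oxo-5-vinyl-1,3-dioxolan-4-yl]pentyl}-3-methylidene-4-[(2Z)-3-(4,4,5,5-tetramethyl-1,3,2-dioxaborolan-2-yl)but-2-en-1-yl]oxolan-2-one
Product: 32 (1S,3E,6E,8S,12S,13R,14R)-8,13-dihydroxycembra-3,6,15(17)-trien-16,14-olide, via O-pinacolboryl macrocycle 31 (not isolated)
Conditions: Pd2(dba)3·CHCl3 (5 mol%), tri(2-furyl)phosphine (20 mol%), THF, 45 °C, syringe-pump addition of 30 to 1 mM; then aq. NH4Cl
Reagents that add atoms: none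
Why: Proposed new method: a macrocyclizing, base-free decarboxylative allyl–alkenyl coupling in which zerovalent palladium ionizes the vinyl cyclic carbonate (loss of CO2) to a zwitterionic π-allylpalladium tertiary alkoxide, the alkoxide acts as internal base by binding the pinacol boronate at the other chain end (which triggers alkenyl transmetalation and prevents the O–Pd chelation that would favor a Z olefin), and reductive elimination at the unhindered CH2 terminus of the syn-π-allyl forms the C4–C5 bond, closes the 14-membered ring, fixes E C6=C7 and leaves the untouched C8 carbinol as its boryl ether; the closest known reaction type is the intermolecular palladium-catalyzed 1,4-coupling of alkenyl- or arylboron reagents with vinyl epoxides together with decarboxylative allylic substitution of vinyl ethylene carbonates, neither of which has been used to close a ring with an alkenylboron partner.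

Step 17
Reactants: 32 (1S,3E,6E,8S,12S,13R,14R)-8,13-dihydroxycembra-3,6,15(17)-trien-16,14-olide
Product: 33 (1S,3E,6E,8S,12S,13R,14R)-13-acetoxy-8-hydroxycembra-3,6,15(17)-trien-16,14-olide
Conditions: Ac2O, pyridine, DMAP (cat.), CH2Cl2, 0 °C
Reagents that add atoms: acetic anhydride CC(=O)OC(C)=O
Why: Selective acylation, since the secondary C13 hydroxyl is acetylated while the tertiary allylic C8 hydroxyl is too hindered to react.

Step 18
Reactants: 33 (1S,3E,6E,8S,12S,13R,14R)-13-acetoxy-8-hydroxycembra-3,6,15(17)-trien-16,14-olide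
Product: 34 (1S,3R,4R,6E,8S,12S,13R,14R)-13-acetoxy-3,4-epoxy-8-hydroxycembra-6,15(17)-dien-16,14-olide (CNP0202356.4)
Conditions: D-fructose-derived Shi ketone (30 mol%), KHSO5 (as 2KHSO5·KHSO4·K2SO4), K2CO3, Bu4NHSO4, aq. Na2B4O7/Na2EDTA buffer, MeCN/CH2(OMe)2, 0 °C
Reagents that add atoms: potassium peroxymonosulfate [K+].[O-]S(=O)(=O)OO
Why: Shi asymmetric epoxidation, in which the chiral dioxirane epoxidizes the electron-rich trisubstituted E C3=C4 alkene through a spiro transition state on the face that gives the (3R,4R)-epoxide, leaving the hindered C6=C7 alkene and the electron-poor methylene lactone untouched.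

**Compound list**
1 | cis-but-2-ene | C/C=C\C | starting material
2 | 2,2-dimethoxyacetaldehyde | COC(OC)C=O | starting material
3 | (Z)-but-2-enylpotassium | C/C=C\C[K] | intermediate
4 | (Z)-but-2-enylbis[(1S,2R,3S,5S)-isopinocampheyl]borane | C/C=C\CB([C@H]1C[C@H]2C[C@@H]([C@@H]1C)C2(C)C)[C@H]1C[C@H]2C[C@@H]([C@@H]1C)C2(C)C | intermediate
5 | (2R,3S)-1,1-dimethoxy-3-methylpent-4-en-2-yl bis(isopinocampheyl)borinate | COC(OC)[C@H](OB([C@H]1C[C@H]2C[C@@H]([C@@H]1C)C2(C)C)[C@H]1C[C@H]2C[C@@H]([C@@H]1C)C2(C)C)[C@@H](C)C=C | intermediate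
6 | (2R,3S)-1,1-dimethoxy-3-methylpent-4-en-2-ol | COC(OC)[C@H](O)[C@@H](C)C=C | intermediate
7 | triethyl{[(2R,3S)-1,1-dimethoxy-3-methylpent-4-en-2-yl]oxy}silane | COC(OC)[C@H](O[Si](CC)(CC)CC)[C@@H](C)C=C | intermediate
8 | 9-[(3S,4R)-5,5-dimethoxy-3-methyl-4-(triethylsilyloxy)pentyl]-9-borabicyclo[3.3.1]nonane | COC(OC)[C@H](O[Si](CC)(CC)CC)[C@@H](C)CCB1C2CCCC1CCC2 | intermediate
9 | (3S,4R)-5,5-dimethoxy-3-methyl-4-(triethylsilyloxy)pentan-1-ol | COC(OC)[C@H](O[Si](CC)(CC)CC)[C@@H](C)CCO | intermediate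
10 | {[(2R,3S)-5-bromo-1,1-dimethoxy-3-methylpentan-2-yl]oxy}triethylsilane | COC(OC)[C@H](O[Si](CC)(CC)CC)[C@@H](C)CCBr | intermediate
11 | 2-methylprop-2-enal (methacrolein) | CC(=C)C=O | starting material
12 | racemic 2-methylpenta-1,4-dien-3-ol | C=CC(O)C(C)=C | intermediate
13 | (1R)-1-[(2S)-2-methyloxiran-2-yl]prop-2-en-1-ol | C=C[C@@H](O)[C@]1(C)CO1 | intermediate
14 | [(3S,4R)-5,5-dimethoxy-3-methyl-4-(triethylsilyloxy)pentyl]magnesium bromide | COC(OC)[C@H](O[Si](CC)(CC)CC)[C@@H](C)CC[Mg]Br | intermediate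
15 | chloromagnesium (1R)-1-[(2S)-2-methyloxiran-2-yl]prop-2-en-1-olate | C=C[C@@H](O[Mg]Cl)[C@]1(C)CO1 | intermediate
16 | (3R,4S,8S,9R)-10,10-dimethoxy-4,8-dimethyl-9-(triethylsilyloxy)dec-1-ene-3,4-diol | COC(OC)[C@H](O[Si](CC)(CC)CC)[C@@H](C)CCC[C@](C)(O)[C@H](O)C=C | intermediate
17 | (4S,5R)-4-[(4S,5R)-6,6-dimethoxy-4-methyl-5-(triethylsilyloxy)hexyl]-4-methyl-5-vinyl-1,3-dioxolan-2-one | COC(OC)[C@H](O[Si](CC)(CC)CC)[C@@H](C)CCC[C@]1(C)OC(=O)O[C@@H]1C=C | intermediate
18 | (2R,3S)-2-hydroxy-3-methyl-6-[(4S,5R)-4-methyl-2-oxo-5-vinyl-1,3-dioxolan-4-yl]hexanal | O=C[C@H](O)[C@@H](C)CCC[C@]1(C)OC(=O)O[C@@H]1C=C | intermediate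
19 | pent-3-yn-1-ol | CC#CCCO | starting material
20 | alkenylzirconocene: O,C-bis[chlorobis(cyclopentadienyl)zirconium] derivative of (E)-pent-3-en-1-ol-4-yl | C/C(=C\CCO[Zr](Cl)(C1C=CC=C1)C1C=CC=C1)[Zr](Cl)(C1C=CC=C1)C1C=CC=C1 | intermediate
21 | (E)-4-iodopent-3-en-1-ol | C/C(I)=C\CCO | intermediate
22 | (Z)-4-(4,4,5,5-tetramethyl-1,3,2-dioxaborolan-2-yl)pent-3-en-1-ol (boron trans to the CH2 chain) | C/C(=C\CCO)B1OC(C)(C)C(C)(C)O1 | intermediate
23 | (Z)-4-(4,4,5,5-tetramethyl-1,3,2-dioxaborolan-2-yl)pent-3-enal | C/C(=C\CC=O)B1OC(C)(C)C(C)(C)O1 | intermediate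
24 | methyl propiolate | C#CC(=O)OC | starting material
25 | methyl 2-(diisobutylalumanyl)prop-2-enoate | C=C(C(=O)OC)[Al](CC(C)C)CC(C)C | intermediate
26 | methyl (5Z)-3-hydroxy-2-methylidene-6-(4,4,5,5-tetramethyl-1,3,2-dioxaborolan-2-yl)hept-5-enoate (racemic at C3) | C=C(C(=O)OC)C(O)C/C=C(\C)B1OC(C)(C)C(C)(C)O1 | intermediate
27 | methyl (2Z,5Z)-2-(bromomethyl)-6-(4,4,5,5-tetramethyl-1,3,2-dioxaborolan-2-yl)hepta-2,5-dienoate | BrC/C(C(=O)OC)=C\C/C=C(\C)B1OC(C)(C)C(C)(C)O1 | intermediate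
28 | allylindium reagent from 27 (sesquibromide, drawn as the dibromide) | Br[In](Br)C/C(C(=O)OC)=C\C/C=C(\C)B1OC(C)(C)C(C)(C)O1 | intermediate
29 | methyl (3S,4R,5R,6S)-4,5-dihydroxy-6-methyl-2-methylidene-9-[(4S,5R)-4-methyl-2-oxo-5-vinyl-1,3-dioxolan-4-yl]-3-[(2Z)-3-(4,4,5,5-tetramethyl-1,3,2-dioxaborolan-2-yl)but-2-en-1-yl]nonanoate | C=C(C(=O)OC)[C@H](C/C=C(\C)B1OC(C)(C)C(C)(C)O1)[C@@H](O)[C@H](O)[C@@H](C)CCC[C@]2(C)OC(=O)O[C@@H]2C=C | intermediate
30 | (4S,5R)-5-{(1R,2S)-1-hydroxy-2-methyl-5-[(4S,5R)-4-methyl-2-oxo-5-vinyl-1,3-dioxolan-4-yl]pentyl}-3-methylidene-4-[(2Z)-3-(4,4,5,5-tetramethyl-1,3,2-dioxaborolan-2-yl)but-2-en-1-yl]oxolan-2-one | C=C1C(=O)O[C@@H]([C@H](O)[C@@H](C)CCC[C@]2(C)OC(=O)O[C@@H]2C=C)[C@H]1C/C=C(\C)B1OC(C)(C)C(C)(C)O1 | intermediate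
31 | (1S,3E,6E,8S,12S,13R,14R)-13-hydroxy-8-(4,4,5,5-tetramethyl-1,3,2-dioxaborolan-2-yloxy)cembra-3,6,15(17)-trien-16,14-olide | C=C1C(=O)O[C@H]2[C@H](O)[C@@H](C)CCC[C@](C)(OB3OC(C)(C)C(C)(C)O3)/C=C/C/C(C)=C/C[C@@H]12 | intermediate
32 | (1S,3E,6E,8S,12S,13R,14R)-8,13-dihydroxycembra-3,6,15(17)-trien-16,14-olide | C=C1C(=O)O[C@H]2[C@H](O)[C@@H](C)CCC[C@](C)(O)/C=C/C/C(C)=C/C[C@@H]12 | intermediate
33 | (1S,3E,6E,8S,12S,13R,14R)-13-acetoxy-8-hydroxycembra-3,6,15(17)-trien-16,14-olide | C=C1C(=O)O[C@H]2[C@H](OC(C)=O)[C@@H](C)CCC[C@](C)(O)/C=C/C/C(C)=C/C[C@@H]12 | intermediate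
34 | (1S,3R,4R,6E,8S,12S,13R,14R)-13-acetoxy-3,4-epoxy-8-hydroxycembra-6,15(17)-dien-16,14-olide (CNP0202356.4) | C=C1C(=O)O[C@H]2[C@H](OC(C)=O)[C@@H](C)CCC[C@](C)(O)/C=C/C[C@@]3(C)O[C@@H]3C[C@@H]12 | target

**Totals**
Total step count: 18.
Longest linear sequence: 11 steps (steps 1–4, 7–9, 15–18).

**Steps most likely to fail, with fallbacks**

Step 15 (indium allylation). The risks are handling of the free α-hydroxy aldehyde and triple stereodifferentiation in one step. The fallback replaces the aqueous Barbier reaction by a closed-transition-state allylboration. It sets out from hydroxy ester 26 (with aldehyde 18) and comes back at lactone 30. Compound 26 is acetylated (Ac2O, DMAP, CH2Cl2) to methyl (5Z)-3-acetoxy-2-methylidene-6-(pinacolboryl)hept-5-enoate F1. CuCl-catalyzed SN2′ borylation of this acetate (B2pin2, KOAc, DMF) gives the 2-(methoxycarbonyl)allylboronate methyl (2E,5Z)-6-(pinacolboryl)-2-[(pinacolboryl)methyl]hepta-2,5-dienoate F2, in which the C4 chain is cis to CH2B. Heating this boronate with 18 (toluene, 50 °C; then TsOH) transfers the olefin geometry through the chair transition state into the cis lactone. The free α-hydroxyl tethers to boron and directs the 13,14-syn addition, giving 30.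

Step 16 (new macrocyclization). The risks are oligomerization, Z olefin formation and attack at the internal allyl terminus. The fallback uses known chemistry: the C4–C5 bond is made intermolecularly and the ring is closed by the established intramolecular indium allylation of an allylic bromide onto an aldehyde. It sets out from diol 16 (with boronate 26) and comes back at macrocycle 32.
- Selective mesylation of the secondary allylic hydroxyl of 16 and base closure (MsCl, Et3N, CH2Cl2, −30 °C; then K2CO3, MeOH, 0 °C) give the vinyl epoxide triethyl({(2R,3S)-1,1-dimethoxy-3-methyl-6-[(2S,3S)-2-methyl-3-vinyloxiran-2-yl]hexan-2-yl}oxy)silane F3.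
- Miyaura-type 1,4-coupling of this epoxide with 26 (Pd(PPh3)4, THF/H2O, 40 °C) gives methyl (5E,8E,10S,14S,15R)-3,10-dihydroxy-16,16-dimethoxy-6,10,14-trimethyl-2-methylidene-15-(triethylsilyloxy)hexadeca-5,8-dienoate F4.
- N-bromosuccinimide/Me2S, which spares the hindered tertiary alcohol, converts it to methyl (2Z,5E,8E,10S,14S,15R)-2-(bromomethyl)-10-hydroxy-16,16-dimethoxy-6,10,14-trimethyl-15-(triethylsilyloxy)hexadeca-2,5,8-trienoate F5.
- Brief aqueous CF3CO2H gives methyl (2Z,5E,8E,10S,14S,15R)-2-(bromomethyl)-10,15-dihydroxy-6,10,14-trimethyl-16-oxohexadeca-2,5,8-trienoate F6.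
- Indium powder in THF/H2O at 1 mM, then TsOH, closes the ring and the lactone to 32.

Step 18 (late epoxidation). The risk is that the conformational bias of the macrocycle overrides the Shi catalyst and puts oxygen on the wrong face of C3=C4. The fallback is a halohydrin route that delivers oxygen to the face opposite to the one electrophiles attack. It sets out from 33 and comes back at 34. N-bromosuccinimide in THF/H2O at 0 °C adds bromine to the accessible face of the trisubstituted alkene and water anti at C4, giving the bromohydrin (1S,3S,4R,6E,8S,12S,13R,14R)-13-acetoxy-3-bromo-4,8-dihydroxycembra-6,15(17)-dien-16,14-olide F7. Ag2O in CH2Cl2 then closes the C4 alkoxide onto C3 with inversion to give 34 without exposing the acetate or the methylene lactone to nucleophilic base.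

Further compounds
F1 | step 15 | methyl (5Z)-3-acetoxy-2-methylidene-6-(4,4,5,5-tetramethyl-1,3,2-dioxaborolan-2-yl)hept-5-enoate (racemic at C3) | C=C(C(=O)OC)C(OC(C)=O)C/C=C(\C)B1OC(C)(C)C(C)(C)O1
F2 | step 15 | methyl (2E,5Z)-6-(4,4,5,5-tetramethyl-1,3,2-dioxaborolan-2-yl)-2-[(4,4,5,5-tetramethyl-1,3,2-dioxaborolan-2-yl)methyl]hepta-2,5-dienoate | COC(=O)/C(CB1OC(C)(C)C(C)(C)O1)=C/C/C=C(\C)B1OC(C)(C)C(C)(C)O1
F3 | step 16 | triethyl({(2R,3S)-1,1-dimethoxy-3-methyl-6-[(2S,3S)-2-methyl-3-vinyloxiran-2-yl]hexan-2-yl}oxy)silane | COC(OC)[C@H](O[Si](CC)(CC)CC)[C@@H](C)CCC[C@]1(C)O[C@H]1C=C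
F4 | step 16 | methyl (5E,8E,10S,14S,15R)-3,10-dihydroxy-16,16-dimethoxy-6,10,14-trimethyl-2-methylidene-15-(triethylsilyloxy)hexadeca-5,8-dienoate (epimers at C3) | C=C(C(=O)OC)C(O)C/C=C(\C)C/C=C/[C@@](C)(O)CCC[C@H](C)[C@@H](O[Si](CC)(CC)CC)C(OC)OC
F5 | step 16 | methyl (2Z,5E,8E,10S,14S,15R)-2-(bromomethyl)-10-hydroxy-16,16-dimethoxy-6,10,14-trimethyl-15-(triethylsilyloxy)hexadeca-2,5,8-trienoate | BrC/C(C(=O)OC)=C\C/C=C(\C)C/C=C/[C@@](C)(O)CCC[C@H](C)[C@@H](O[Si](CC)(CC)CC)C(OC)OC
F6 | step 16 | methyl (2Z,5E,8E,10S,14S,15R)-2-(bromomethyl)-10,15-dihydroxy-6,10,14-trimethyl-16-oxohexadeca-2,5,8-trienoate | BrC/C(C(=O)OC)=C\C/C=C(\C)C/C=C/[C@@](C)(O)CCC[C@H](C)[C@@H](O)C=O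
F7 | step 18 | (1S,3S,4R,6E,8S,12S,13R,14R)-13-acetoxy-3-bromo-4,8-dihydroxycembra-6,15(17)-dien-16,14-olide | C=C1C(=O)O[C@H]2[C@H](OC(C)=O)[C@@H](C)CCC[C@](C)(O)/C=C/C[C@@](C)(O)[C@@H](Br)C[C@@H]12
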